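## Structural features

Trisindolal (13) is built from three indole nuclei joined at one sp3 methine carbon: ring A is attached through C3 and carries a formyl group on the adjacent C2, while rings B and C are plain indol-3-yl groups with free N–H. The methine carbon bears two identical indol-3-yl groups, so it is not a stereocentre; the molecule has no stereogenic element and hence no adjacent stereocentres to relate. The fragile parts are the triarylmethane C–H (easily oxidised to a cationic azafulvenium dye), the indole C3–methine bonds (protonation at C3 opens retro-Friedel–Crafts exchange of indole units) and the aldehyde. In acid, C2 of ring B or ring C can attack the formyl carbon and close a six-membered ring on the way to an indolo[3,2-b]carbazole. The real difficulty is desymmetrisation: one of three indoles must carry both the methine at C3 and a carbonyl carbon at C2, in a crowded ortho relationship. Acid-mediated condensation of indoles with one-carbon electrophiles cannot give this pattern selectively, and one of three similar indoles cannot be formylated at C2 afterwards. The key step exploits the contiguous N1–C2(CHO)–C3(CH) array of ring A: C2 and C3 are the two carbons of an alkyne placed ortho to an anilide nitrogen, with C2 already carrying the aldehyde as an acetal. Closing N1–C2 and joining C3 to the methine carbon in one palladium-mediated event builds the pyrrole ring of ring A and the triarylmethane together.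

## Logic of the disconnections

**13 ⇒ 12.** The two carbamate N–C(=O) bonds on N1 of rings B and C are cut last. While acylated, these rings are poor nucleophiles at C2 and poor leaving groups at C3, so the acid-sensitive events of the end game are run before they are freed. The gain is a robust penultimate compound, not a simpler skeleton. The forward step must cleave two carbamates without acid and without touching an aldehyde that has no α-hydrogen.

**12 ⇒ 11.** The formyl C=O is traced back to the two C–OEt bonds of a diethyl acetal. A free aldehyde conjugated to an alkyne would not survive amine, organometallic and palladium steps, and the acetal carries C2 at the final oxidation level, so no redox step is needed. The forward step needs acid mild enough for the carbamates and the triarylmethane, and it is placed while rings B and C are still deactivated.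

**11 ⇒ 4 + 9 (through 10).** N1–C2 and C3–methine are cut, which opens the pyrrole ring of ring A. This is the only place where the dissymmetry of the molecule resides: the cut yields an anilide bearing an acetal-terminated alkyne and a symmetrical diindolylmethyl electrophile of similar size, so the synthesis becomes convergent. The forward step requires zerovalent palladium to ionise 9, the nitrogen of 4 to add 5-endo to the alkyne, C–C reductive elimination to outrun protonation, and the N-acyl group of 10 to fall off in the same flask.

**4 ⇒ 3 ⇒ 1 + 2.** The N–C(=O) bond of the trifluoroacetamide is cut, then the aryl–alkyne C–C bond. The acyl group is only an acidifying activator for nitrogen, and the aryl–alkyne bond is the standard cross-coupling bond, leading to two commercial materials. The demands are a coupling at room temperature that leaves the acetal and the free amine alone, and an acylation buffered against acid.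

**9 ⇒ 8 ⇒ 7 + 6, and 7 ⇒ 5.** The carbonate O–C(=O) bond is cut, then one methine–C3 bond, then the C3–Mg bond back to the C3–I bond. Because the carbinol is symmetrical, both halves come from the same N-protected indole series, and aldehyde plus aryl-metal is the shortest assembly. The forward step needs a metalation at C3 that leaves the carbamate intact and a trap of the alkoxide in the flask, so that the ionisable diarylmethanol is never handled free.

## Other disconnections considered

**Alternative 1:** The cut is the C2–C3 bond of ring A.

- **Forward step.** The isocyanide A1, which holds the 1,1-diindolylethene unit ortho to the isocyano group, would be treated with tributyltin hydride (A2) and a radical initiator. The stannyl radical adds to the isocyanide carbon, the imidoyl radical closes 5-exo-trig onto the styrenic carbon, the diindolylmethyl radical takes hydrogen from A2, and tautomerisation gives the 2-stannylindole A3.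
- **In its favour.** The conditions are neutral and tolerate free indole N–H, so no carbamates would be needed; on this point it is better than the chosen plan. The C2–tin bond is a general handle for analogues, on which it is also better.
- **Against it here.** A3 carries tin, not a formyl group, so further operations (tin–halogen exchange and formylation or carbonylation) would follow on an unprotected triindolylmethane. A1 contains an enamine-like, readily protonated diindolylethene that must survive formamide dehydration. The cyclised radical is doubly indolyl-stabilised, so hydrogen transfer may be slow and dimerisation may compete. Stoichiometric tin is used.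
- **Comparison.** On structure the two plans are equal in closing the pyrrole ring of ring A last on a preformed diindolyl unit, and equal in avoiding acid during ring formation. The chosen plan forms two skeletal bonds and delivers C2 at the aldehyde oxidation level, whereas this one forms one skeletal bond. On mechanism it is a radical chain as opposed to an organopalladium cycle. On step economy it is the longer route.

**Alternative 2:** The cuts are N1–C2 and C2–C3, a [4+1] annulation.

- **Forward step.** The sulfonamido ketone A4, ethyl bromoacetate (A5) and a carbonate base would give N-alkylation, intramolecular aldol addition of the glycinate methylene to the ketone and dehydration, leading to the N-sulfonyl indole-2-carboxylate A6.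
- **In its favour.** It needs no transition metal and no inert-atmosphere catalysis, so it is better on cost and operational simplicity. It forms two ring bonds in one flask, where it is the equal of the chosen plan. A4 should be reachable in few steps by a double Friedel–Crafts condensation at the aldehyde carbon of a glyoxal-type precursor.
- **Against it here.** The ketone of A4 is flanked by the bulky diindolylmethyl group, and its α-C–H is doubly benzylic, so enolisation competes with the aldol step. The free indole N–H groups may be alkylated by A5. A6 has the ester oxidation level and an N-sulfonyl group, so desulfonylation, reduction and re-oxidation must follow.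
- **Comparison.** On structure both plans build ring A around the preformed diindolylmethyl unit. On mechanism the polar sequence is simpler and better precedented for plain substrates. On step economy it is worse after the key step: three operations against two unmaskings.

**Alternative 3:** The cuts are C3–C3a and N1–C2, a Fischer indolisation.

- **Forward step.** The phenylhydrazone A8 of the keto ester A7 would be heated with acid. The ene-hydrazine undergoes [3,3] rearrangement, rearomatisation, aminal closure and loss of ammonia, giving the indole-2-carboxylate A9. A8 is drawn as the Z isomer; its geometry is immaterial for the rearrangement.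
- **In its favour.** The benzene ring of ring A comes from the cheapest aryl source, with no halide and no metal, which is better than the chosen plan on cost. The regiochemistry is unambiguous because A7 has a single enolisable α-position. Convergence is equal to the chosen plan.
- **Against it here.** Acid and heat meet a 3,3'-diindolylmethane that is the β-substituent of the hydrazone, so protonation at C3 of an indole and retro-Michael or retro-Friedel–Crafts loss of an indole unit are likely. A9 again needs reduction and re-oxidation at C2.
- **Comparison.** On structure ring A is made from the arene side instead of the alkyne side. On mechanism a sigmatropic step replaces catalysis, but it runs under the conditions this skeleton tolerates least. On step economy the overall count is about equal to the chosen plan.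

Key step: step 4

## Remarks and assumptions

- **Halide choice.** The 3-iodoindole 5 is used in place of the 3-bromo analogue, because iodine–magnesium exchange at −20 °C should outrun attack of the reagent on the carbamate.
- **Fate of the trifluoroacetyl group.** In step 4 the methoxide released from 9 is assumed to remove the trifluoroacetyl group of 10 as its methyl ester, with K2CO3 acting as a proton shuttle that is returned unchanged.
- **Atom balance of step 4.** 4 (C15H16F3NO3) + 9 (C29H32N2O7) → 11 (C40H45N3O6) + CO2 + CF3CO2CH3.
- **Order of unmasking.** The acetal is hydrolysed before the carbamates are removed, so that acid meets the molecule only while rings B and C are N-acylated.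

## Route

Step 1
Reactants: 1 2-iodoaniline; 2 3,3-diethoxyprop-1-yne
Product: 3 2-(3,3-diethoxyprop-1-yn-1-yl)aniline
Conditions: PdCl2(PPh3)2 (2 mol%), CuI (4 mol%), Et3N, rt
Reagents that add atoms: none
Why: Sonogashira coupling; the aryl iodide undergoes oxidative addition at room temperature, the free amine and the base-stable acetal are tolerated, and without an acidifying N-acyl group the alkynylaniline should not cyclise under these conditions.

Step 2
Reactants: 3 2-(3,3-diethoxyprop-1-yn-1-yl)aniline
Product: 4 N-[2-(3,3-diethoxyprop-1-yn-1-yl)phenyl]-2,2,2-trifluoroacetamide
Conditions: (CF3CO)2O, Et3N, CH2Cl2, 0 °C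
Reagents that add atoms: trifluoroacetic anhydride, O=C(OC(=O)C(F)(F)F)C(F)(F)F
Why: N-acylation of an aniline with an anhydride; excess amine keeps the medium basic so the diethyl acetal should survive, and the trifluoroacetyl group gives the N–H acidity that the aminopalladation needs.

Step 3
Reactants: 5 tert-butyl 3-iodoindole-1-carboxylate; 6 tert-butyl 3-formylindole-1-carboxylate
Product: 9 bis[1-(tert-butoxycarbonyl)indol-3-yl]methyl methyl carbonate, via 3-indolylmagnesium chloride 7 (not isolated), via chloromagnesium alkoxide 8 (not isolated)
Conditions: iPrMgCl·LiCl, THF, −20 °C; then 6, −20 to 0 °C; then ClCO2Me, 0 °C to rt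
Reagents that add atoms: methyl chloroformate, COC(=O)Cl
Why: Iodine–magnesium exchange followed by Grignard 1,2-addition to the aldehyde and O-acylation of the magnesium alkoxide in the same flask, so the ionisable diarylmethanol is never isolated; the two Boc groups lower the donor strength of the indoles enough for 9 to be handled (Et3N-deactivated silica), and the carbinol carbon bears two identical aryl groups, so no stereocentre arises.

Step 4
Reactants: 4 N-[2-(3,3-diethoxyprop-1-yn-1-yl)phenyl]-2,2,2-trifluoroacetamide; 9 bis[1-(tert-butoxycarbonyl)indol-3-yl]methyl methyl carbonate
Product: 11 3-{bis[1-(tert-butoxycarbonyl)indol-3-yl]methyl}-2-(diethoxymethyl)-1H-indole, via N-trifluoroacetylindole 10 (not isolated)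
Conditions: Pd(PPh3)4 (5 mol%), K2CO3 (anhydrous), 9 (1.2 equiv), THF, 60 °C, Ar
Reagents that add atoms: none
Why: The step is an aminopalladation–reductive elimination of a 2-alkynyltrifluoroacetanilide with a benzylic electrophile (Cacchi indole synthesis), the closest known cases being the same reaction with allyl carbonates and benzyl halides. Zerovalent palladium ionises the doubly benzylic carbonate 9 with loss of CO2 and methoxide to an η3-diindolylmethyl complex of divalent palladium, whose cationic metal centre binds the alkyne of 4. The trifluoroacetamide, deprotonated by methoxide or K2CO3, adds through nitrogen to the distal alkyne carbon anti to palladium, which closes the pyrrole ring of ring A in the 5-endo-dig mode and forms N1–C2; reductive elimination from the resulting indol-3-yl(diindolylmethyl)palladium species forms the C3–methine bond and returns zerovalent palladium. The N-trifluoroacetyl group of 10 is then removed by the methanol–methoxide formed in the flask, which should give 11 with free N1–H. No stereocentre arises, because the methine carbon carries two identical indol-3-yl groups. Three selectivities are needed: C–C reductive elimination in preference to protonation of the indol-3-ylpalladium intermediate, favoured by anhydrous base and by a diarylmethyl ligand without β-hydrogen; C3 and not nitrogen as the final site of the diindolylmethyl group, favoured because an N-alkylated trifluoroacetamide is itself a doubly benzylic amide that should re-ionise under the same catalyst; and integrity of the electrophile, favoured by the two Boc groups, which keep 9 from ionising spontaneously to an azafulvenium ion. The acetal is inert to the weakly basic, anhydrous medium.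

Step 5
Reactants: 11 3-{bis[1-(tert-butoxycarbonyl)indol-3-yl]methyl}-2-(diethoxymethyl)-1H-indole
Product: 12 3-{bis[1-(tert-butoxycarbonyl)indol-3-yl]methyl}-1H-indole-2-carbaldehyde
Conditions: PPTS (cat.), acetone–H2O (10:1), rt
Reagents that add atoms: water, O
Why: Acid-catalysed acetal hydrolysis through an oxocarbenium ion stabilised by ring A; rings B and C are still N-acylated, so their C2 positions should not attack the oxocarbenium or formyl carbon and retro-Friedel–Crafts exchange is disfavoured, and the carbamates are stable to this weak acid.

Step 6
Reactants: 12 3-{bis[1-(tert-butoxycarbonyl)indol-3-yl]methyl}-1H-indole-2-carbaldehyde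
Product: 13 trisindolal (3-[di(1H-indol-3-yl)methyl]-1H-indole-2-carbaldehyde)
Conditions: K2CO3, MeOH–THF, 40 °C, Ar
Reagents that add atoms: none
Why: Base-mediated methanolysis of N-Boc indoles, which behave as activated carbamates because the indolide is a good leaving group; the aldehyde has no α-hydrogen and is deactivated as a vinylogous formamide, so it should survive, and exclusion of air limits oxidation of the triarylmethane C–H.

## Compound list

1 | 2-iodoaniline | Nc1ccccc1I | starting material
2 | 3,3-diethoxyprop-1-yne | CCOC(OCC)C#C | starting material
3 | 2-(3,3-diethoxyprop-1-yn-1-yl)aniline | CCOC(OCC)C#Cc1ccccc1N | intermediate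
4 | N-[2-(3,3-diethoxyprop-1-yn-1-yl)phenyl]-2,2,2-trifluoroacetamide | CCOC(OCC)C#Cc1ccccc1NC(=O)C(F)(F)F | intermediate
5 | tert-butyl 3-iodoindole-1-carboxylate | Ic1cn(C(=O)OC(C)(C)C)c2ccccc12 | starting material
6 | tert-butyl 3-formylindole-1-carboxylate | O=Cc1cn(C(=O)OC(C)(C)C)c2ccccc12 | starting material
7 | [1-(tert-butoxycarbonyl)indol-3-yl]magnesium chloride (as its LiCl complex) | Cl[Mg]c1cn(C(=O)OC(C)(C)C)c2ccccc12 | intermediate (not isolated)
8 | chloromagnesium bis[1-(tert-butoxycarbonyl)indol-3-yl]methanolate | Cl[Mg]OC(c1cn(C(=O)OC(C)(C)C)c2ccccc12)c1cn(C(=O)OC(C)(C)C)c2ccccc12 | intermediate (not isolated)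
9 | bis[1-(tert-butoxycarbonyl)indol-3-yl]methyl methyl carbonate | COC(=O)OC(c1cn(C(=O)OC(C)(C)C)c2ccccc12)c1cn(C(=O)OC(C)(C)C)c2ccccc12 | intermediate
10 | 3-{bis[1-(tert-butoxycarbonyl)indol-3-yl]methyl}-2-(diethoxymethyl)-1-(trifluoroacetyl)indole | CCOC(OCC)c1n(C(=O)C(F)(F)F)c2ccccc2c1C(c1cn(C(=O)OC(C)(C)C)c2ccccc12)c1cn(C(=O)OC(C)(C)C)c2ccccc12 | intermediate (not isolated)
11 | 3-{bis[1-(tert-butoxycarbonyl)indol-3-yl]methyl}-2-(diethoxymethyl)-1H-indole | CCOC(OCC)c1[nH]c2ccccc2c1C(c1cn(C(=O)OC(C)(C)C)c2ccccc12)c1cn(C(=O)OC(C)(C)C)c2ccccc12 | intermediate
12 | 3-{bis[1-(tert-butoxycarbonyl)indol-3-yl]methyl}-1H-indole-2-carbaldehyde | O=Cc1[nH]c2ccccc2c1C(c1cn(C(=O)OC(C)(C)C)c2ccccc12)c1cn(C(=O)OC(C)(C)C)c2ccccc12 | intermediate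
13 | trisindolal, 3-[di(1H-indol-3-yl)methyl]-1H-indole-2-carbaldehyde | O=Cc1[nH]c2ccccc2c1C(c1c[nH]c2ccccc12)c1c[nH]c2ccccc12 | target

## Step count and least certain steps

Total step count: 6. Longest linear sequence: 5 steps (steps 1, 2, 4, 5 and 6, from 1 to 13). The carbonate branch adds one step (step 3) before the convergence.

**Step 4, the key step.** The most likely failure is that reductive elimination to the bulky secondary diindolylmethyl group is slower than protonation of the indol-3-ylpalladium intermediate, so that ring A closes without substitution at C3. The η3 complex could also be consumed by methoxide or by nitrogen alkylation before the alkyne is engaged. The fallback separates the two bond formations. It sets out from 3: cycloisomerisation with CuI (10 mol%) in DMF at 100 °C, a 5-endo-dig hydroamination of a 2-alkynylaniline, would give 2-(diethoxymethyl)-1H-indole F1. The free C3 position of F1 would then be alkylated with 9 under Pd2(dba)3/DPEphos in toluene at 50 °C. This is a palladium-catalysed C3-benzylation of an indole with a benzylic carbonate, in which the indole attacks the η3 complex from outside the metal, so protonation of an aryl–palladium bond no longer competes. The fallback comes back to the route at 11.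

**Step 3.** The likely failures are attack of the arylmagnesium species on a carbamate carbonyl, or migration of the metal before addition. In the trapping stage, incomplete acylation of the hindered alkoxide or ionisation of the product during isolation may occur. The fallback avoids a basic carbanion and separates the two events. It sets out from 6: [RhCl(cod)]2-catalysed 1,2-addition of the commercial tert-butyl 3-(4,4,5,5-tetramethyl-1,3,2-dioxaborolan-2-yl)indole-1-carboxylate with K3PO4 in dioxane–H2O at 60 °C would give bis[1-(tert-butoxycarbonyl)indol-3-yl]methanol F2. F2 is isolated on deactivated silica and acylated with ClCO2Me and pyridine in CH2Cl2 at 0 °C, coming back at 9.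

**Step 5.** The likely failures are acid-induced loss of a carbamate followed by ring closure of the freed indole onto the oxocarbenium carbon, or sluggish hydrolysis next to the bulky C3 substituent. The fallback carries C2 at the alcohol oxidation level and reaches the aldehyde by a neutral oxidation, so no acid is used. It sets out from 1:

- Sonogashira coupling with tert-butyldimethyl(prop-2-yn-1-yloxy)silane under the conditions of step 1 would give 2-{3-[(tert-butyldimethylsilyl)oxy]prop-1-yn-1-yl}aniline F3.
- Trifluoroacetylation as in step 2 would give N-(2-{3-[(tert-butyldimethylsilyl)oxy]prop-1-yn-1-yl}phenyl)-2,2,2-trifluoroacetamide F4.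
- The palladium-catalysed cyclisation–coupling with 9 as in step 4 would pass through 3-{bis[1-(tert-butoxycarbonyl)indol-3-yl]methyl}-2-{[(tert-butyldimethylsilyl)oxy]methyl}-1-(trifluoroacetyl)indole F5, which is not isolated, and give 3-{bis[1-(tert-butoxycarbonyl)indol-3-yl]methyl}-2-{[(tert-butyldimethylsilyl)oxy]methyl}-1H-indole F6.
- Desilylation with TBAF buffered by acetic acid in THF at 0 °C would give (3-{bis[1-(tert-butoxycarbonyl)indol-3-yl]methyl}-1H-indol-2-yl)methanol F7.
- Oxidation with MnO2 in CH2Cl2 at room temperature comes back at 12.

**Step 6.** The likely failures are incomplete cleavage of the second carbamate, base-induced side reactions at the formyl group, or oxidation of the triarylmethane C–H in the basic medium. The fallback inverts the order of unmasking so that the aldehyde stays protected during the basic step. It sets out from 11: K2CO3 in MeOH–THF at 40 °C would give 2-(diethoxymethyl)-3-[di(1H-indol-3-yl)methyl]-1H-indole F8. The acetal of F8 would then be hydrolysed under the mildest conditions available (PPTS in acetone–H2O at 0 °C, with close monitoring to forestall ring closure onto the formyl carbon), coming back at 13.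

## Further compounds

F1 | step 4 | 2-(diethoxymethyl)-1H-indole | CCOC(OCC)c1cc2ccccc2[nH]1
F2 | step 3 | bis[1-(tert-butoxycarbonyl)indol-3-yl]methanol | OC(c1cn(C(=O)OC(C)(C)C)c2ccccc12)c1cn(C(=O)OC(C)(C)C)c2ccccc12
F3 | step 5 | 2-{3-[(tert-butyldimethylsilyl)oxy]prop-1-yn-1-yl}aniline | CC(C)(C)[Si](C)(C)OCC#Cc1ccccc1N
F4 | step 5 | N-(2-{3-[(tert-butyldimethylsilyl)oxy]prop-1-yn-1-yl}phenyl)-2,2,2-trifluoroacetamide | CC(C)(C)[Si](C)(C)OCC#Cc1ccccc1NC(=O)C(F)(F)F
F5 | step 5 | 3-{bis[1-(tert-butoxycarbonyl)indol-3-yl]methyl}-2-{[(tert-butyldimethylsilyl)oxy]methyl}-1-(trifluoroacetyl)indole | CC(C)(C)[Si](C)(C)OCc1n(C(=O)C(F)(F)F)c2ccccc2c1C(c1cn(C(=O)OC(C)(C)C)c2ccccc12)c1cn(C(=O)OC(C)(C)C)c2ccccc12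
F6 | step 5 | 3-{bis[1-(tert-butoxycarbonyl)indol-3-yl]methyl}-2-{[(tert-butyldimethylsilyl)oxy]methyl}-1H-indole | CC(C)(C)[Si](C)(C)OCc1[nH]c2ccccc2c1C(c1cn(C(=O)OC(C)(C)C)c2ccccc12)c1cn(C(=O)OC(C)(C)C)c2ccccc12
F7 | step 5 | (3-{bis[1-(tert-butoxycarbonyl)indol-3-yl]methyl}-1H-indol-2-yl)methanol | OCc1[nH]c2ccccc2c1C(c1cn(C(=O)OC(C)(C)C)c2ccccc12)c1cn(C(=O)OC(C)(C)C)c2ccccc12
F8 | step 6 | 2-(diethoxymethyl)-3-[di(1H-indol-3-yl)methyl]-1H-indole | CCOC(OCC)c1[nH]c2ccccc2c1C(c1c[nH]c2ccccc12)c1c[nH]c2ccccc12
A1 | alternative 1 | 3,3'-[2-(2-isocyanophenyl)ethene-1,1-diyl]bis(1H-indole) | [C-]#[N+]c1ccccc1C=C(c1c[nH]c2ccccc12)c1c[nH]c2ccccc12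
A2 | alternative 1 | tributyltin hydride | CCCC[SnH](CCCC)CCCC
A3 | alternative 1 | 3-[di(1H-indol-3-yl)methyl]-2-(tributylstannyl)-1H-indole | CCCC[Sn](CCCC)(CCCC)c1[nH]c2ccccc2c1C(c1c[nH]c2ccccc12)c1c[nH]c2ccccc12
A4 | alternative 2 | N-{2-[2,2-di(1H-indol-3-yl)acetyl]phenyl}-4-methylbenzenesulfonamide | Cc1ccc(cc1)S(=O)(=O)Nc1ccccc1C(=O)C(c1c[nH]c2ccccc12)c1c[nH]c2ccccc12
A5 | alternative 2 | ethyl bromoacetate | CCOC(=O)CBr
A6 | alternative 2 | ethyl 3-[di(1H-indol-3-yl)methyl]-1-[(4-methylphenyl)sulfonyl]indole-2-carboxylate | CCOC(=O)c1n(S(=O)(=O)c2ccc(C)cc2)c2ccccc2c1C(c1c[nH]c2ccccc12)c1c[nH]c2ccccc12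
A7 | alternative 3 | ethyl 4,4-di(1H-indol-3-yl)-2-oxobutanoate | CCOC(=O)C(=O)CC(c1c[nH]c2ccccc12)c1c[nH]c2ccccc12
A8 | alternative 3 | ethyl (2Z)-4,4-di(1H-indol-3-yl)-2-(2-phenylhydrazinylidene)butanoate | CCOC(=O)/C(=N\Nc1ccccc1)CC(c1c[nH]c2ccccc12)c1c[nH]c2ccccc12
A9 | alternative 3 | ethyl 3-[di(1H-indol-3-yl)methyl]-1H-indole-2-carboxylate | CCOC(=O)c1[nH]c2ccccc2c1C(c1c[nH]c2ccccc12)c1c[nH]c2ccccc12
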